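## The problem

The target is a germacranolide-type lactone: a ten-membered carbocycle C1–C10 with two trisubstituted ring olefins, C4=C5 and C9=C10, both Z (methyls C15 on C4 and C14 on C10). A γ-lactone is cis-fused across C6–C7 (O on C6, carbonyl C12, C11 on C7 bearing the exocyclic C13 methylene), C8 carries an angelate, and C1 and C3 carry free hydroxyls.

Five stereocentres have to be set: 1S, 3S, 6S, 7S, 8R. C6, C7 and C8 are contiguous, and O6 and O8 are both anti to the C11 arm on C7 when C5–C9 is drawn as a zigzag. An aldol can therefore set C7/C8, and C7 can then direct C6.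

C1 and C3 form an anti-1,3-diol on the far side of the ring, out of reach of acyclic induction from C6–C8. C3 has to be fixed by the ring-forming event, and C1 can then be derived from C3.

The ten-membered ring is the kinetic obstacle. It helps that the two Z olefins and the cis-lactone remove rotors and fold a seco-chain back on itself.

Several groups are fragile:
- The α-methylene lactone is a Michael acceptor and a good dipolarophile, so it must come late.
- The angelate drifts to the tiglate under base or nucleophilic catalysis and cannot be present during enolate chemistry.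
- The allylic C1/C3 carbinols and the dienylic C6–O bond ionise under acid.
- A β-hydroxy ketone at C1/C3 can dehydrate.
- (Z)-Enals on the way can lose their geometry.

The enabling feature is the C1–C2–C3 unit: two oxygens 1,3 to each other across a CH2, each carbinol attached to the methyl-bearing carbon of a Z olefin. At the ketone level at C1 this is an isoxazoline (C1=N, O–C3). That is the adduct of a C1 nitrile oxide with a C2=C3 vinyl group, and the vinyl group is simply the end of a (Z)-C2=C3–C4(C15)=C5 diene.

## Retrosynthesis

**C8 ester and diol unmasking (40 ⇒ 39 ⇒ 36 + 37).** The C8–O acyl bond is cut, with the diol held as acetonide 39 until the last step. The angelate has to follow all enolate chemistry, and a free diol would compete in the acylation, so the order is acylation of alcohol 36 with angelic acid 37, then mild acetal cleavage. The forward acylation must esterify a hindered allylic alcohol without Z to E drift.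

**C11=C13 (35 ⇒ 33 ⇒ 32).** The methylene is removed to the saturated lactone 32 through Mannich base 33. Carrying it through the ring closure is not an option, because a nitrile oxide would add to it first. The forward step needs a lactone enolate, so the diol is masked as acetonide 32 and O8 stays silylated.

**C1–H and N–O (32 ⇒ 31 ⇒ 30 ⇒ 28).** The anti-diol 31 comes from hydroxyl-directed reduction of β-hydroxy enone 30, so C1 follows from C3. Ketone 30 is the N–O cleavage product of isoxazoline 28. Compared with building the diol by a separate aldol on an open chain, this asks for only one externally controlled centre.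

**Key disconnection (28 ⇒ 25): C1–C2 and C3–O.** Cutting C2–C3 instead would call for a macro-aldol of an enolisable methyl ketone with no handle on C3. Cutting C3–C4 or C5–C6 leaves the diol to be built stepwise on the chain. Oxime 25 has two rings and one stereocentre fewer, and its ends are a (Z)-enal oxime and a (Z)-diene. The forward reaction must deliver carbon to C2 and oxygen to C3, pick the vinyl group over three trisubstituted olefins, beat dimerisation, and choose one face at C3.

**Dipole precursor (25 ⇒ 24 ⇒ 23 ⇒ 22).** The oxime comes from enal 24, the enal from allylic alcohol 23, and 23 from bis-silyl ether 22 by removal of the primary silyl group in the presence of the hindered secondary one. Only functional-group changes are involved.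

**Lactone and C5–C6 (22 ⇒ 20 ⇒ 19 + 12).** The C6–O and C6–H bonds are cut: lactone 22 arises from hydride addition to dienone 20 and closure of the C6 alkoxide onto the C12 methyl ester. Adding the dienyl metal to a C6 aldehyde would form the same bond, but Felkin–Anh control would then give the C6 epimer; hydride addition to the ketone gives the needed 1,2-anti sense. The C5–C6 bond is cut to thioester 19 and dienylstannane 12. A neutral thioester–stannane coupling is preferred to an organolithium addition because of the C12 ester and the β-silyloxy group.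

**C7–C8 (19 ⇒ 18 ⇒ 17 ⇒ 15 + 6).** An anti-aldol of succinate imide 15 with (Z)-enal 6 sets both centres. The imide enolises only at C7, and the auxiliary becomes the C6 acyl handle. O8 is γ to the C12 ester and must be silylated at once (18) so that it cannot lactonise. The non-chelating silyl ether is also what the Felkin–Anh step needs.

**Both Z olefins from one building block (6, 12 ⇒ 3 ⇒ 1; 15 ⇒ 13 + 14).** (Z)-Iodoalkenol 3, from directed carbomagnesiation of propargyl alcohol 1, serves twice. Silylation and formylation give 6 (C8, C9, C10, C14, C1). Oxidation to 7, methylenation with 8 and stannylation via 10 give 12 (C5, C4, C15, C3, C2). Imide 15 is the acylation product of oxazolidinone 13 with acid chloride 14.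

## Roads not taken

**Alternative 1:** The ring is not closed but uncovered. A terpene-derived bicycle of two six-membered rings would carry a 1,2-diol on the shared C3–C8 bond, and Pb(OAc)4 (tetravalent lead) would cleave it to the cyclodecadienedione A1.
- Merits: glycol cleavage is fast and has no entropic penalty. Both Z olefins are fixed beforehand inside six-membered rings. The C11=C13 methylene is already present. In certainty of ring formation, and in not needing a late enolate methylenation, this road is better than the chosen one.
- Weak points: the doubly unsaturated, heavily oxygenated bicycle with its tetrasubstituted diol is long to build. A1 then holds two enones (C3 and C8) that must be reduced with different stereochemical demands. C7 is α to the C8 ketone with the C6 silyloxy group β to it, so epimerisation and elimination threaten. C12 must still be oxidised and lactonised, and four oxygens (C1, C3, C6, C8) must be told apart.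
- What the chosen plan sets against it: the oxygens arrive already differentiated (lactone at C6, silyl ether at C8, isoxazoline for C1/C3), and only one redox event follows ring formation.

**Alternative 2:** The C5–C6 bond is cut. Pd2(dba)3 (zerovalent palladium) with copper thiophene-2-carboxylate (CuTC, monovalent copper) would couple a C6 thioester with a (Z)-C5 alkenylstannane within one chain and give the ten-membered enone A2.
- Merits: neutral conditions. C1, C3, C7 and C8 are all set on the open chain by acyclic methods, so C3 does not depend on the ring closure. In that respect it is better than the chosen plan.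
- Weak points: closing a ten-membered ring between two sp2 centres at high dilution invites protodestannylation and oligomers. The C6 ketone must afterwards be reduced under macrocyclic rather than Felkin–Anh control. The anti-diol needs its own aldol, directed reduction and two silyl groups on the chain, which lengthens the linear sequence.
- Comparison: the ring-closure risk is comparable. The chosen plan answers with a step that forms two rings and two bonds and brings both diol oxygens in latent form. It uses the same thioester–stannane coupling intermolecularly (step 11), where it is secure, and sets C6 before the ring exists.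

**Alternative 3:** The C3–C4 bond is cut. CrCl2 (divalent chromium) with catalytic NiCl2 (divalent nickel) would turn a (Z)-C4 alkenyl iodide into an alkenylchromium that adds to a C3 aldehyde, giving A3, the C1 silyl ether of the target.
- Merits: very late and convergent, chemoselective for the aldehyde, with retention of the trisubstituted olefin geometry. Only a desilylation follows. In endgame length, and in precedent for medium rings, it is better than the chosen plan.
- Weak points: the seco-aldehyde must carry the α-methylene lactone and the angelate through its whole assembly. The C3 aldehyde has a β-silyloxy group at C1 and can eliminate. The C3 configuration is decided in the macrocyclisation with no reliable model, and with O1 silylated there is no directed reduction to correct it.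
- Comparison: both roads leave C3 to the ring closure. The chosen plan keeps the two acrylate-type esters out of the ring-forming step, makes C3–O and the latent C1 carbonyl in one concerted event, and derives C1 from C3.

Key step: step 16

Remarks.
- Atom numbers C1–C15 are those of the ring skeleton and are used for open-chain intermediates as well.
- Metal alkoxides, enolates, N-metallated forms and tetrahedral adducts count as reacting forms of a numbered compound, except alkoxide 21, the only form of that intermediate.
- Assumption on the chemistry: the aldol of step 8 is taken to run through the magnesium-chelated (Z)-enolate, attacked on the face away from the benzyl group (the sense of imide enolate alkylations). This fixes the (4S)-auxiliary.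

## Route

Step 1
Reactants: 1 propargyl alcohol
Product: 3 (2Z)-3-iodo-2-methylprop-2-en-1-ol, via alkenylmagnesium alkoxide 2 (not isolated)
Conditions: MeMgBr (2.5 equiv), CuI (10 mol %), THF, −10 °C to rt; then I2, −10 °C
Reagents that add atoms: methylmagnesium bromide C[Mg]Br; iodine [I][I]
Why: Alkoxide-directed anti carbomagnesiation of a propargylic alcohol puts methyl on the internal carbon and magnesium on the terminal carbon, cis to CH2O in a five-membered chelate. Iodinolysis with retention gives the Z iodide.

Step 2
Reactants: 3 (2Z)-3-iodo-2-methylprop-2-en-1-ol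
Product: 4 (2Z)-1-(tert-butyldimethylsilyloxy)-3-iodo-2-methylprop-2-ene
Conditions: TBSCl, imidazole, CH2Cl2, 0 °C to rt
Reagents that add atoms: tert-butyldimethylsilyl chloride CC(C)(C)[Si](C)(C)Cl
Why: Routine silylation of a primary allylic alcohol; the iodoalkene is untouched.

Step 3
Reactants: 4 (2Z)-1-(tert-butyldimethylsilyloxy)-3-iodo-2-methylprop-2-ene
Product: 6 (2Z)-4-(tert-butyldimethylsilyloxy)-3-methylbut-2-enal, via alkenyllithium 5 (not isolated)
Conditions: t-BuLi (2.05 equiv), Et2O, −78 °C; then DMF, −78 to 0 °C; pH 7 buffer
Reagents that add atoms: N,N-dimethylformamide CN(C)C=O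
Why: Iodine–lithium exchange proceeds with retention and the alkenyllithium is formylated by DMF. Keeping the exchange at −78 °C in ether avoids the retro-Brook silyl shift and loss of geometry.

Step 4
Reactants: 3 (2Z)-3-iodo-2-methylprop-2-en-1-ol
Product: 7 (2Z)-3-iodo-2-methylprop-2-enal
Conditions: MnO2 (activated, excess), CH2Cl2, rt, dark
Reagents that add atoms: none
Why: Heterogeneous allylic oxidation under neutral conditions; the aldehyde is filtered and used at once to limit Z to E drift.

Step 5
Reactants: 7 (2Z)-3-iodo-2-methylprop-2-enal; 8 methyltriphenylphosphonium bromide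
Product: 10 (1Z)-1-iodo-2-methylbuta-1,3-diene, via methylenetriphenylphosphorane 9 (not isolated)
Conditions: 8, NaN(SiMe3)2, THF, 0 °C; then 7, −78 to 0 °C; product kept as a pentane/ether solution
Reagents that add atoms: none
Why: Wittig methylenation of an enal. The non-stabilised ylide attacks the carbonyl far faster than the iodoalkene, whose geometry is not involved.

Step 6
Reactants: 10 (1Z)-1-iodo-2-methylbuta-1,3-diene
Product: 12 tributyl[(1Z)-2-methylbuta-1,3-dien-1-yl]stannane, via dienyllithium 11 (not isolated)
Conditions: t-BuLi (2.05 equiv), Et2O, −78 °C; then Bu3SnCl, −78 °C to rt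
Reagents that add atoms: tributyltin chloride CCCC[Sn](Cl)(CCCC)CCCC
Why: Iodine–lithium exchange and stannylation both go with retention. The stannane is a non-volatile, storable form of the (Z)-dienyl unit.

Step 7
Reactants: 13 (4S)-4-benzyl-1,3-oxazolidin-2-one; 14 methyl 4-chloro-4-oxobutanoate
Product: 15 methyl 4-[(4S)-4-benzyl-2-oxo-1,3-oxazolidin-3-yl]-4-oxobutanoate
Conditions: n-BuLi, THF, −78 °C; then 14, −78 to 0 °C
Reagents that add atoms: none
Why: N-acylation of the lithiated oxazolidinone by an acid chloride; the methyl ester does not react at this temperature.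

Step 8
Reactants: 15 methyl 4-[(4S)-4-benzyl-2-oxo-1,3-oxazolidin-3-yl]-4-oxobutanoate; 6 (2Z)-4-(tert-butyldimethylsilyloxy)-3-methylbut-2-enal
Product: 17 methyl (3R,4R,5Z)-3-{[(4S)-4-benzyl-2-oxo-1,3-oxazolidin-3-yl]carbonyl}-7-(tert-butyldimethylsilyloxy)-4-hydroxy-6-methylhept-5-enoate, via trimethylsilyl ether 16 (not isolated)
Conditions: MgCl2 (20 mol %), Et3N (2 equiv), TMSCl (1.5 equiv), EtOAc, rt; then PPTS (cat.), MeOH, 0 °C, brief
Reagents that add atoms: none
Why: Magnesium halide-catalysed direct anti-aldol of an N-acyloxazolidinone: soft enolisation occurs only at the chelated imide (C7), and the enal adds through a boat-type transition state to the enolate face away from the benzyl group. This should set C7 and C8 anti with the absolute sense drawn. Silylation of the aldolate by TMSCl turns the catalyst over and keeps O8 off the C12 ester until the brief acidic methanolysis.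

Step 9
Reactants: 17 anti-aldol adduct
Product: 18 methyl (3R,4R,5Z)-3-{[(4S)-4-benzyl-2-oxo-1,3-oxazolidin-3-yl]carbonyl}-4,7-bis(tert-butyldimethylsilyloxy)-6-methylhept-5-enoate
Conditions: TBSOTf, 2,6-lutidine, CH2Cl2, −78 °C, on the crude alcohol
Reagents that add atoms: tert-butyldimethylsilyl triflate CC(C)(C)[Si](C)(C)OS(=O)(=O)C(F)(F)F
Why: Silyl triflate with a hindered base silylates the secondary allylic alcohol at low temperature without forming an alkoxide, so neither retro-aldol nor lactonisation onto C12 can compete.

Step 10
Reactants: 18 bis-silyl imide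
Product: 19 methyl (3R,4R,5Z)-4,7-bis(tert-butyldimethylsilyloxy)-3-(ethylsulfanylcarbonyl)-6-methylhept-5-enoate
Conditions: EtSH, n-BuLi, THF, 0 °C
Reagents that add atoms: ethanethiol CCS
Why: Lithium thiolate cleaves N-acyloxazolidinones at the exocyclic carbonyl even when α-branched. The methyl ester is much less electrophilic and the weakly basic thiolate should not epimerise C7.

Step 11
Reactants: 19 thioester; 12 tributyl[(1Z)-2-methylbuta-1,3-dien-1-yl]stannane
Product: 20 methyl (3R,5Z)-3-[(1R,2Z)-1,4-bis(tert-butyldimethylsilyloxy)-3-methylbut-2-en-1-yl]-6-methyl-4-oxoocta-5,7-dienoate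
Conditions: Pd2(dba)3 (2.5 mol %), P(2-furyl)3 (10 mol %), copper thiophene-2-carboxylate (CuTC, 1.5 equiv), THF, rt to 40 °C
Reagents that add atoms: none
Why: Liebeskind–Srogl ketone synthesis: the copper carboxylate activates the thioester toward zerovalent palladium and takes up the thiolate, and the alkenylstannane transmetalates with retention of the Z geometry. The medium is neutral, so the α-stereocentre, the β-silyloxy group and the methyl ester are not at risk.

Step 12
Reactants: 20 dienone
Product: 22 (4S,5S)-4-[(1R,2Z)-1,4-bis(tert-butyldimethylsilyloxy)-3-methylbut-2-en-1-yl]-5-[(1Z)-2-methylbuta-1,3-dien-1-yl]oxolan-2-one, via lithium alkoxide 21 (not isolated)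
Conditions: LiBH(s-Bu)3 (1.1 equiv), THF, −78 °C, then 0 °C; aq. NH4Cl; DBU (cat.), CH2Cl2, rt if any hydroxy ester remains
Reagents that add atoms: none
Why: Felkin–Anh 1,2-reduction: the branched C8 carbon stands anti to the bulky hydride, which passes the hydrogen on C7. For a ketone this places O6 anti to the C11 arm (6S), a sense reinforced by the anti β-silyloxy group. The C6 alkoxide then closes onto the C12 methyl ester to give the cis-lactone. An acyclic β,β-disubstituted enone is expected to take hydride at the carbonyl and not in conjugate fashion.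

Step 13
Reactants: 22 bis-silyl lactone
Product: 23 (4S,5S)-4-[(1R,2Z)-1-(tert-butyldimethylsilyloxy)-4-hydroxy-3-methylbut-2-en-1-yl]-5-[(1Z)-2-methylbuta-1,3-dien-1-yl]oxolan-2-one
Conditions: HF·pyridine, pyridine, THF, 0 °C
Reagents that add atoms: none
Why: Buffered fluoride removes a primary allylic TBS ether much faster than the secondary one at C8, which is flanked by the ring-fusion carbon and a Z olefin. Lactone and diene are inert.

Step 14
Reactants: 23 primary allylic alcohol
Product: 24 (2Z)-4-(tert-butyldimethylsilyloxy)-2-methyl-4-{(2S,3S)-2-[(1Z)-2-methylbuta-1,3-dien-1-yl]-5-oxooxolan-3-yl}but-2-enal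
Conditions: Dess–Martin periodinane, NaHCO3, CH2Cl2, 0 °C
Reagents that add atoms: none
Why: Buffered Dess–Martin oxidation of an allylic alcohol is fast and non-basic, so the Z geometry of the new enal should be kept; the aldehyde is used directly.

Step 15
Reactants: 24 (Z)-enal
Product: 25 (E)-oxime of 24 (C1 aldoxime; cis-lactone; Z C4=C5 diene; Z C9=C10; C8 OTBS)
Conditions: NH2OH·HCl (1.1 equiv), pyridine, EtOH, 0 °C
Reagents that add atoms: hydroxylamine hydrochloride Cl.NO
Why: Oxime condensation at the aldehyde is far faster than any attack on the lactone. The oxime geometry is immaterial because the next step makes the linear nitrile oxide.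

Step 16
Reactants: 25 (Z)-enal oxime
Product: 28 isoxazoline-bridged ten-membered cis-lactone (C1=N and O–C3; 3S,6S,7S,8R; 4Z,9Z; C8 OTBS), via hydroximoyl chloride 26 (not isolated), via nitrile oxide 27 (not isolated)
Conditions: aq. NaOCl, CH2Cl2, Et3N (cat.), 0 °C to rt; 25 added by syringe pump to a final concentration of about 2 mM
Reagents that add atoms: none
Why: NaOCl chlorinates the aldoxime to hydroximoyl chloride 26, which loses HCl at the basic interface to give the conjugated nitrile oxide 27; 27 adds to the C2=C3 vinyl group in a concerted, suprafacial [3+2] cycloaddition. The closest known reaction type is the intramolecular nitrile oxide–olefin cycloaddition used to close medium and large carbocycles from ω-alkenyl nitrile oxides. The ten-membered carbocycle closes through the C1–C2 bond in the bridged mode (dipole carbon to the unsubstituted olefin terminus), and the isoxazoline closes through the C3–O bond as a five-membered ring spanning C1 and C3. The only new stereocentre, C3, is controlled by the diene conformation: the Z C4=C5 olefin turns the vinyl group out of the diene plane to relieve A1,3 strain with C6, and the dipole, held by the C6–C10 tether with its cis-lactone and Z C9=C10 olefin, can reach only the vinyl face turned toward that tether, which is expected to give 3S. Carbon-to-C2, oxygen-to-C3 regiochemistry is the inherent one for a monosubstituted olefin, and the vinyl group is a much better dipolarophile than the trisubstituted C4=C5 and C9=C10 olefins. Cyclisation must beat dimerisation to the furoxan; slow generation of 27 at high dilution and the slow dimerisation of an α-branched, conjugated nitrile oxide are relied on for this. No epimerisable centre or free hydroxyl is exposed to the hypochlorite.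

Step 17
Reactants: 28 isoxazoline
Product: 30 β-hydroxy enone (C1 ketone conjugated to Z C9=C10; 3S hydroxyl; cis-lactone; C8 OTBS), via β-hydroxy imine 29 (not isolated)
Conditions: Mo(CO)6 (1.2 equiv), MeCN/H2O (15:1), 80 °C
Reagents that add atoms: water O
Why: Mo(CO)6 cleaves the N–O bond reductively without touching C=C bonds, and the resulting N–H imine hydrolyses in the wet medium. Lactone and silyl ether are stable under these near-neutral conditions.

Step 18
Reactants: 30 β-hydroxy enone
Product: 31 anti-1,3-diol (1S,3S; cis-lactone; C8 OTBS)
Conditions: Me4NBH(OAc)3, MeCN/AcOH (1:1), −30 °C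
Reagents that add atoms: none
Why: Evans–Saksena reduction: the C3 hydroxyl exchanges onto boron and delivers hydride intramolecularly through a six-membered chair-like transition state, giving the 1,3-anti diol and hence 1S. The reagent reduces the enone carbonyl only and leaves the lactone alone.

Step 19
Reactants: 31 anti-diol
Product: 32 C1,C3-acetonide of 31 (isopropylidene acetal; C8 OTBS)
Conditions: 2,2-dimethoxypropane, PPTS (cat.), CH2Cl2, rt
Reagents that add atoms: 2,2-dimethoxypropane COC(C)(C)OC
Why: Acid-catalysed transacetalisation. The anti-diol gives a twist-boat dioxane that the seven-atom C4–C10 bridge can span, and PPTS is too weak to ionise the allylic carbinols.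

Step 20
Reactants: 32 acetonide
Product: 33 C11 dimethylaminomethyl lactone (Mannich base; C11 epimers)
Conditions: LiN(i-Pr)2 (1.1 equiv), THF, −78 °C; then CH2=NMe2 iodide (Eschenmoser's salt), −78 to 0 °C
Reagents that add atoms: Eschenmoser's salt C=[N+](C)C.[I-]
Why: C11 is the only enolisable position and all hydroxyls are masked, so the lactone enolate is aminomethylated cleanly (Mannich reaction). The new C11 centre is of no consequence.

Step 21
Reactants: 33 Mannich base
Product: 35 α-methylene lactone acetonide (C11=C13; C8 OTBS), via trimethylammonium iodide 34 (not isolated)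
Conditions: MeI, MeOH/CH2Cl2, rt; then aq. NaHCO3, EtOAc, rt
Reagents that add atoms: none
Why: Exhaustive N-methylation followed by E1cB elimination of trimethylamine under bicarbonate is the standard mild entry to α-methylene lactones.

Step 22
Reactants: 35 α-methylene lactone acetonide
Product: 36 C8 alcohol (α-methylene lactone; C1,C3-acetonide)
Conditions: Bu4NF, AcOH (1:1), THF, 0 °C to rt
Reagents that add atoms: none
Why: Acetic acid-buffered fluoride removes the secondary TBS ether while suppressing alkoxide or fluoride addition to the methylene lactone; the acetonide is untouched.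

Step 23
Reactants: 36 C8 alcohol; 37 angelic acid
Product: 39 C8 angelate acetonide, via mixed anhydride 38 (not isolated)
Conditions: 37, 2,4,6-trichlorobenzoyl chloride, Et3N, toluene, rt; then 36, toluene, 80 °C, no DMAP
Reagents that add atoms: none
Why: Yamaguchi-type mixed-anhydride esterification run without a nucleophilic catalyst, the variant that acylates hindered alcohols with angelic acid without isomerisation to the tiglate. Only O8 is free.

Step 24
Reactants: 39 angelate acetonide
Product: 40 target (CNP0152559.4)
Conditions: PPTS (cat.), MeOH, rt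
Reagents that add atoms: none
Why: Acid-catalysed transacetalisation to methanol cleaves the strained anti-acetonide readily. The angelate, the methylene lactone and the allylic carbinols should tolerate this weak acid.

## Compound list

1 | propargyl alcohol | C#CCO | starting material
2 | bromomagnesium (2Z)-3-(bromomagnesio)-2-methylprop-2-en-1-olate (not isolated) | Br[Mg]/C=C(/C)CO[Mg]Br | intermediate
3 | (2Z)-3-iodo-2-methylprop-2-en-1-ol | OC/C(C)=C\I | intermediate
4 | (2Z)-1-(tert-butyldimethylsilyloxy)-3-iodo-2-methylprop-2-ene | CC(C)(C)[Si](C)(C)OC/C(C)=C\I | intermediate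
5 | [(1Z)-3-(tert-butyldimethylsilyloxy)-2-methylprop-1-en-1-yl]lithium (not isolated) | [Li]/C=C(/C)CO[Si](C)(C)C(C)(C)C | intermediate
6 | (2Z)-4-(tert-butyldimethylsilyloxy)-3-methylbut-2-enal | O=C/C=C(/C)CO[Si](C)(C)C(C)(C)C | intermediate
7 | (2Z)-3-iodo-2-methylprop-2-enal | O=C/C(C)=C\I | intermediate
8 | methyltriphenylphosphonium bromide | C[P+](c1ccccc1)(c1ccccc1)c1ccccc1.[Br-] | starting material
9 | methylenetriphenylphosphorane (not isolated) | C=P(c1ccccc1)(c1ccccc1)c1ccccc1 | intermediate
10 | (1Z)-1-iodo-2-methylbuta-1,3-diene | C=C/C(C)=C\I | intermediate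
11 | [(1Z)-2-methylbuta-1,3-dien-1-yl]lithium (not isolated) | [Li]/C=C(/C)C=C | intermediate
12 | tributyl[(1Z)-2-methylbuta-1,3-dien-1-yl]stannane | CCCC[Sn](CCCC)(CCCC)/C=C(/C)C=C | intermediate
13 | (4S)-4-benzyl-1,3-oxazolidin-2-one | O=C1N[C@@H](Cc2ccccc2)CO1 | starting material
14 | methyl 4-chloro-4-oxobutanoate | COC(=O)CCC(Cl)=O | starting material
15 | methyl 4-[(4S)-4-benzyl-2-oxo-1,3-oxazolidin-3-yl]-4-oxobutanoate | COC(=O)CCC(=O)N1[C@@H](Cc2ccccc2)COC1=O | intermediate
16 | trimethylsilyl ether of aldol adduct 17 (not isolated) | COC(=O)C[C@@H](C(=O)N1[C@@H](Cc2ccccc2)COC1=O)[C@H](O[Si](C)(C)C)/C=C(C)\CO[Si](C)(C)C(C)(C)C | intermediate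
17 | methyl (3R,4R,5Z)-3-{[(4S)-4-benzyl-2-oxo-1,3-oxazolidin-3-yl]carbonyl}-7-(tert-butyldimethylsilyloxy)-4-hydroxy-6-methylhept-5-enoate | COC(=O)C[C@@H](C(=O)N1[C@@H](Cc2ccccc2)COC1=O)[C@H](O)/C=C(C)\CO[Si](C)(C)C(C)(C)C | intermediate
18 | methyl (3R,4R,5Z)-3-{[(4S)-4-benzyl-2-oxo-1,3-oxazolidin-3-yl]carbonyl}-4,7-bis(tert-butyldimethylsilyloxy)-6-methylhept-5-enoate | COC(=O)C[C@@H](C(=O)N1[C@@H](Cc2ccccc2)COC1=O)[C@H](O[Si](C)(C)C(C)(C)C)/C=C(C)\CO[Si](C)(C)C(C)(C)C | intermediate
19 | methyl (3R,4R,5Z)-4,7-bis(tert-butyldimethylsilyloxy)-3-(ethylsulfanylcarbonyl)-6-methylhept-5-enoate | COC(=O)C[C@@H](C(=O)SCC)[C@H](O[Si](C)(C)C(C)(C)C)/C=C(C)\CO[Si](C)(C)C(C)(C)C | intermediate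
20 | methyl (3R,5Z)-3-[(1R,2Z)-1,4-bis(tert-butyldimethylsilyloxy)-3-methylbut-2-en-1-yl]-6-methyl-4-oxoocta-5,7-dienoate | COC(=O)C[C@@H](C(=O)/C=C(/C)C=C)[C@H](O[Si](C)(C)C(C)(C)C)/C=C(C)\CO[Si](C)(C)C(C)(C)C | intermediate
21 | lithium (6S)-alkoxide of the hydroxy ester from 20 (not isolated) | COC(=O)C[C@@H]([C@@H](O[Li])/C=C(/C)C=C)[C@H](O[Si](C)(C)C(C)(C)C)/C=C(C)\CO[Si](C)(C)C(C)(C)C | intermediate
22 | (4S,5S)-4-[(1R,2Z)-1,4-bis(tert-butyldimethylsilyloxy)-3-methylbut-2-en-1-yl]-5-[(1Z)-2-methylbuta-1,3-dien-1-yl]oxolan-2-one | C=C/C(C)=C\[C@@H]1OC(=O)C[C@@H]1[C@H](O[Si](C)(C)C(C)(C)C)/C=C(C)\CO[Si](C)(C)C(C)(C)C | intermediate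
23 | (4S,5S)-4-[(1R,2Z)-1-(tert-butyldimethylsilyloxy)-4-hydroxy-3-methylbut-2-en-1-yl]-5-[(1Z)-2-methylbuta-1,3-dien-1-yl]oxolan-2-one | C=C/C(C)=C\[C@@H]1OC(=O)C[C@@H]1[C@H](O[Si](C)(C)C(C)(C)C)/C=C(C)\CO | intermediate
24 | (2Z)-4-(tert-butyldimethylsilyloxy)-2-methyl-4-{(2S,3S)-2-[(1Z)-2-methylbuta-1,3-dien-1-yl]-5-oxooxolan-3-yl}but-2-enal (4R) | C=C/C(C)=C\[C@@H]1OC(=O)C[C@@H]1[C@H](O[Si](C)(C)C(C)(C)C)/C=C(C)\C=O | intermediate
25 | (E)-oxime of 24 | C=C/C(C)=C\[C@@H]1OC(=O)C[C@@H]1[C@H](O[Si](C)(C)C(C)(C)C)/C=C(C)\C=N\O | intermediate
26 | hydroximoyl chloride from 25 (not isolated) | C=C/C(C)=C\[C@@H]1OC(=O)C[C@@H]1[C@H](O[Si](C)(C)C(C)(C)C)/C=C(C)\C(Cl)=NO | intermediate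
27 | nitrile oxide from 25 (not isolated) | C=C/C(C)=C\[C@@H]1OC(=O)C[C@@H]1[C@H](O[Si](C)(C)C(C)(C)C)/C=C(C)\C#[N+][O-] | intermediate
28 | isoxazoline-bridged ten-membered cis-lactone (C1=N, O–C3; 3S,6S,7S,8R; 4Z,9Z; C8 OTBS) | C1C(=O)O[C@H]2/C=C(/C)[C@@H]3CC(=NO3)/C(C)=C\[C@@H](O[Si](C)(C)C(C)(C)C)[C@@H]12 | intermediate
29 | β-hydroxy N–H imine at C1 with 3S hydroxyl (not isolated) | C1C(=O)O[C@H]2/C=C(/C)[C@@H](O)CC(=N)/C(C)=C\[C@@H](O[Si](C)(C)C(C)(C)C)[C@@H]12 | intermediate
30 | β-hydroxy enone (C1 ketone, 3S hydroxyl; ring centres as in 28) | C1C(=O)O[C@H]2/C=C(/C)[C@@H](O)CC(=O)/C(C)=C\[C@@H](O[Si](C)(C)C(C)(C)C)[C@@H]12 | intermediate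
31 | anti-1,3-diol (1S,3S; ring centres as in 28; C8 OTBS) | C1C(=O)O[C@H]2/C=C(/C)[C@@H](O)C[C@H](O)/C(C)=C\[C@@H](O[Si](C)(C)C(C)(C)C)[C@@H]12 | intermediate
32 | C1,C3-isopropylidene acetal of 31 | C1C(=O)O[C@H]2/C=C(/C)[C@@H]3C[C@H](OC(C)(C)O3)/C(C)=C\[C@@H](O[Si](C)(C)C(C)(C)C)[C@@H]12 | intermediate
33 | C11 dimethylaminomethyl derivative of 32 (C11 epimers) | CN(C)CC1C(=O)O[C@H]2/C=C(/C)[C@@H]3C[C@H](OC(C)(C)O3)/C(C)=C\[C@@H](O[Si](C)(C)C(C)(C)C)[C@@H]12 | intermediate
34 | trimethylammonium iodide of 33 (not isolated) | C[N+](C)(C)CC1C(=O)O[C@H]2/C=C(/C)[C@@H]3C[C@H](OC(C)(C)O3)/C(C)=C\[C@@H](O[Si](C)(C)C(C)(C)C)[C@@H]12.[I-] | intermediate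
35 | α-methylene lactone acetonide (C8 OTBS) | C=C1C(=O)O[C@H]2/C=C(/C)[C@@H]3C[C@H](OC(C)(C)O3)/C(C)=C\[C@@H](O[Si](C)(C)C(C)(C)C)[C@@H]12 | intermediate
36 | C8 alcohol (α-methylene lactone, C1,C3-acetonide) | C=C1C(=O)O[C@H]2/C=C(/C)[C@@H]3C[C@H](OC(C)(C)O3)/C(C)=C\[C@@H](O)[C@@H]12 | intermediate
37 | angelic acid, (2Z)-2-methylbut-2-enoic acid | C/C=C(/C)C(=O)O | starting material
38 | angelic 2,4,6-trichlorobenzoic anhydride (not isolated) | C/C=C(/C)C(=O)OC(=O)c1c(Cl)cc(Cl)cc1Cl | intermediate
39 | C8 angelate of 36 (acetonide) | C=C1C(=O)O[C@H]2/C=C(/C)[C@@H]3C[C@H](OC(C)(C)O3)/C(C)=C\[C@@H](OC(=O)/C(C)=C\C)[C@@H]12 | intermediate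
40 | CNP0152559.4 (1S,3S,6S,7S,8R; 4Z,9Z) | C=C1C(=O)O[C@H]2/C=C(/C)[C@@H](O)C[C@H](O)/C(C)=C\[C@@H](OC(=O)/C(C)=C\C)[C@@H]12 | target

## Step count and least certain steps

Total: 24 steps. Longest linear sequence: 20 steps (steps 1, 2, 3 and 8–24, from propargyl alcohol 1).

**Step 16 (key step).** Three things can go wrong.
- Dimerisation of the nitrile oxide to the furoxan may outrun a strained ten-membered closure.
- The dipole may add to an internal olefin or with reversed orientation.
- Facial selectivity at C3 may be poor, since it rests on a conformational argument only.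

The fallback separates cycloaddition from ring closure. It sets out from thioester 19 and returns at 28.
1. Buffered HF·pyridine removes the primary silyl group to give hydroxy thioester F1.
2. Dess–Martin oxidation gives enal F2, and NH2OH·HCl/pyridine gives oxime F3.
3. N-Chlorosuccinimide in DMF gives hydroximoyl chloride F4, so the stannane never meets positive chlorine.
4. Slow addition of Et3N in the presence of excess stannane 12 releases nitrile oxide F5, which adds intermolecularly to the vinyl terminus of 12 to give isoxazoline F6. The C3 epimers are separated here.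
5. An intramolecular thioester–stannane coupling (Pd2(dba)3, copper thiophene-2-carboxylate, high dilution) closes the ring at C5–C6 to macrocyclic ketone F7.
6. LiBH(s-Bu)3 reduction of F7 and closure of the C6 alkoxide onto the C12 ester give 28.

**Step 8.** The γ-enolisable (Z)-enal may lose its geometry under Et3N/TMSCl over the long reaction time, the β,β-disubstituted enal may add slowly, and O8 may close onto the C12 ester during removal of the TMS group. The fallback sets out from 15 and 6 and returns at 17. The dibutylboron enolate of 15 (Bu2BOTf, i-Pr2NEt, −78 °C) is added to 6 precomplexed with Et2AlCl. This is an open transition state at low temperature, in which the boron-chelated enolate reacts on the same face and gives the same anti adduct. The mixture is quenched cold at pH 7 and the crude alcohol is silylated as in step 9. This makes no compound outside the list, entry none F0.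

**Step 12.** Facial selectivity at C6 may be poor if the Felkin–Anh bias of C7 is weak, hydride may add in conjugate fashion, and the (Z)-dienone may equilibrate with its 2H-pyran valence isomer before reduction. The fallback replaces substrate control by reagent control and sets out from 20 and returns at 22. Corey–Bakshi–Shibata reduction with the (S)-B-methyl oxazaborolidine and catecholborane in toluene at −78 °C is strictly 1,2-selective and is expected to give 6S if the dienyl group acts as the larger substituent. DBU-catalysed closure of the resulting hydroxy ester (neutral form of 21) follows. This makes no compound outside the list, entry none F0.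

**Step 15.** The α-methyl (Z)-enal may drift to the E isomer through reversible conjugate addition of hydroxylamine or pyridine during oxidation and oximation; the E isomer cannot cyclise. The fallback avoids the aldehyde altogether and sets out from alcohol 23, returning at 28 through 27. CBr4/PPh3 gives allylic bromide F8, AgNO2 in ether gives primary nitro compound F9, and Mukaiyama dehydration (PhNCO, Et3N cat., toluene, high dilution) generates nitrile oxide 27 slowly under non-oxidative conditions.

**Step 23.** The angelate may isomerise to the tiglate, or the hindered C8 hydroxyl may acylate sluggishly. The fallback builds the Z olefin on the ester and sets out from 36, returning at 39. Alcohol 36 is acylated with 2-[bis(2,2,2-trifluoroethoxy)phosphoryl]propanoic acid (carbodiimide, DMAP) to phosphonate F10. Still–Gennari olefination with acetaldehyde (KN(SiMe3)2, 18-crown-6, THF, −78 °C) then gives the (Z)-2-methylbut-2-enoate.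

## Further compounds

F1 | step 16 | methyl (3R,4R,5Z)-4-(tert-butyldimethylsilyloxy)-3-(ethylsulfanylcarbonyl)-7-hydroxy-6-methylhept-5-enoate | COC(=O)C[C@@H](C(=O)SCC)[C@H](O[Si](C)(C)C(C)(C)C)/C=C(C)\CO
F2 | step 16 | methyl (3R,4R,5Z)-4-(tert-butyldimethylsilyloxy)-3-(ethylsulfanylcarbonyl)-6-methyl-7-oxohept-5-enoate | COC(=O)C[C@@H](C(=O)SCC)[C@H](O[Si](C)(C)C(C)(C)C)/C=C(C)\C=O
F3 | step 16 | (E)-oxime of F2 | COC(=O)C[C@@H](C(=O)SCC)[C@H](O[Si](C)(C)C(C)(C)C)/C=C(C)\C=N\O
F4 | step 16 | hydroximoyl chloride of F3 | COC(=O)C[C@@H](C(=O)SCC)[C@H](O[Si](C)(C)C(C)(C)C)/C=C(C)\C(Cl)=NO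
F5 | step 16 | nitrile oxide from F4 (not isolated) | COC(=O)C[C@@H](C(=O)SCC)[C@H](O[Si](C)(C)C(C)(C)C)/C=C(C)\C#[N+][O-]
F6 | step 16 | open-chain isoxazoline (3S) with C6 ethyl thioester and (Z)-C5 tributylstannyl group | COC(=O)C[C@@H](C(=O)SCC)[C@H](O[Si](C)(C)C(C)(C)C)/C=C(C)\C1=NO[C@@H](C1)/C(C)=C\[Sn](CCCC)(CCCC)CCCC
F7 | step 16 | isoxazoline-bridged (4Z,9Z)-cyclodecadien-6-one with C7 methyl acetate arm and C8 OTBS | COC(=O)C[C@H]1C(=O)/C=C(/C)[C@@H]2CC(=NO2)/C(C)=C\[C@H]1O[Si](C)(C)C(C)(C)C
F0 | step 8 | none | none
F0 | step 12 | none | none
F8 | step 15 | C1 allylic bromide corresponding to alcohol 23 | C=C/C(C)=C\[C@@H]1OC(=O)C[C@@H]1[C@H](O[Si](C)(C)C(C)(C)C)/C=C(C)\CBr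
F9 | step 15 | C1 primary nitro compound corresponding to alcohol 23 | C=C/C(C)=C\[C@@H]1OC(=O)C[C@@H]1[C@H](O[Si](C)(C)C(C)(C)C)/C=C(C)\C[N+](=O)[O-]
F10 | step 23 | C8 2-[bis(2,2,2-trifluoroethoxy)phosphoryl]propanoate of 36 | C=C1C(=O)O[C@H]2/C=C(/C)[C@@H]3C[C@H](OC(C)(C)O3)/C(C)=C\[C@@H](OC(=O)C(C)P(=O)(OCC(F)(F)F)OCC(F)(F)F)[C@@H]12
A1 | alternative 1 | (4Z,9Z)-cyclodeca-4,9-diene-3,8-dione with C1 hydroxyl, C6 triethylsilyloxy group and C7 3-(triethylsilyloxy)prop-1-en-2-yl group | C=C(CO[Si](CC)(CC)CC)[C@H]1[C@@H](O[Si](CC)(CC)CC)/C=C(/C)C(=O)C[C@H](O)/C(C)=C\C1=O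
A2 | alternative 2 | (4Z,9Z)-cyclodecadien-6-one with C7 methyl acetate arm, C1 and C3 OTBS, C8 p-methoxybenzyl ether | COC(=O)C[C@H]1C(=O)/C=C(/C)[C@@H](O[Si](C)(C)C(C)(C)C)C[C@H](O[Si](C)(C)C(C)(C)C)/C(C)=C\[C@H]1OCc2ccc(OC)cc2
A3 | alternative 3 | C1 tert-butyldimethylsilyl ether of the target | C=C1C(=O)O[C@H]2/C=C(/C)[C@@H](O)C[C@H](O[Si](C)(C)C(C)(C)C)/C(C)=C\[C@@H](OC(=O)/C(C)=C\C)[C@@H]12
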